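Start from 2.00%, the impurity share φ, defined as the charge of protic impurity over the charge of starting material: if each impurity molecule destroys one molecule of starting material, φ is what this side reaction can take from the flask, with the impurity as its limiting reagent. The ochre run had 3.00%, so work with the fraction of the charge that the impurity leaves to the other steps, 98.0% in the flask against 97.0% in the ochre run. If that small loss scales target and isomer of the product alike, it cancels in their ratio ρ, so carry the ochre curve of ρ over to the flask, granting that this is a guess.

- ochre: starting material 16 mM; protic impurity 0.48 mM; run made earlier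
- flask: starting material 16 mM; protic impurity 0.320 mM; time 15 d

ochre run (percent of the starting material charged)

| time / h | target / % | isomer of the product / % |
|---|---|---|
| 3.00 | 6.2 | 1.4 |
| 10.0 | 14.5 | 3.8 |
| 15.0 | 17.3 | 4.8 |
| 25.0 | 20.1 | 7.5 |
| 40.0 | 19.4 | 9.6 |

(readings scatter by 0.5 percentage points)

- no earlier run changes the charge of protic impurity; that part of a forecast is a guess

* ratio of target to isomer of the product at 30 min
* ratio of target to isomer of the product at 15 d
* which of target and isomer of the product there is more of at 15 d

Draw that curve as a straight line in ln ρ. The ochre readings start at ρ = 4.43 at 3.00 h, a loose value, the isomer reading of 1.4% carrying 0.5 percentage points, and end at 2.02 at 40.0 h, which gives a fall in ln ρ of λ = 0.0212 h⁻¹. Running back, the line gives my own ρ = 4.67 at 30 min. Running forward, it crosses ρ = 1 at 3.05 d, and by 15 d it has reached 0.00228. The readings end at 40.0 h, earlier than both, so I commit to the crossing and the direction but not to that last value, which is my own and stands against the forecast's 0.25.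

The forecast gives 4.6 at 30 min, 0.25 at 15 d and isomer of the product ahead, in its words “I expect isomer to lead clearly”.

The flask gives 5.89 at 30 min and 0.282 at 15 d, with isomer of the product ahead at 7.69% against 2.17% of target.

    starting material + protic impurity → quenched substrate (k = 0.780 L mol⁻¹ min⁻¹)
    target ⇌ isomer of the product (k = 8.10 × 10⁻⁵ min⁻¹)
    target → over-reaction product (k = 4.60 × 10⁻⁴ min⁻¹)
    starting material ⇌ dormant form (K = 0.650, k = 0.00350 min⁻¹)
    starting material ⇌ target (K = 1.90, k = 5.10 × 10⁻⁴ min⁻¹)
    starting material ⇌ isomer of the product (K = 2.10, k = 8.50 × 10⁻⁵ min⁻¹)

At 15.0 d the flask holds 2.00% of quenched substrate, matching φ, with protic impurity down to 0% of its charge. For the neighbour flask with 0.13 mM of protic impurity, φ comes to 0.812%; that flask holds 0.812% of quenched substrate, and its ratio at 15 d is 0.282.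

The data were computed with made-up constants; the scatter is artificial.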